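Count turnovers. This flask must make 400 molecules of X per Q charged to convert 20% of its Z: that is its turnover bill, a turnover number.

the same everywhere: Z 0.20 M

| charge | Q | remark |
|---|---|---|
| autumn | 0.14 mM | run made earlier |
| winter | 0.22 mM | run made earlier |
| flask | 0.10 mM |  |

- autumn (time / h: X / %, Z / %): 0.417: 16, 82; 0.833: 32, 65; 1.33: 49, 50; 1.50: 54, 50; 2.00: 65, 38; 2.50: 72, 32
- winter (time / h: X / %, Z / %): 0.417: 27, 66; 0.833: 48, 51; 1.33: 67, 34; 1.50: 68, 32; 2.00: 82, 20; 2.50: 89, 13

(scatter of a reading: 2 percentage points)



* apparent order in Q when 20% of the Z are converted (percent change of the rate of making X for one percent more Q charged)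
* factor on the rate of making X when 20% of the Z are converted if Q is charged twice over

Take first the main step by itself, Z turned into X on a Q that stays as charged. At 20% conversion Z stands equal in the three flasks, so each Q turns at one pace and the rate follows the charge: the order is 1, and doubling gives a factor of 2.

Now let Q lose activity with clock time. The bill shrinks as the charge grows, 286 in the autumn run and 182 in the winter run. A larger charge then pays earlier, with more of its Q still working, which lifts the order above 1.

Last comes anything that hangs on Z or X. Both stand equal at equal conversion, so at that point such a term acts alike on each Q, whatever the charge.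

The runs must be compared at equal conversion, not at equal time. Drawn straight between the readings, X reaches 20% at 0.521 h in the autumn run, and drawn straight from the start to the first reading, it reaches 20% at 0.309 h in the winter run. Taking the rate at that conversion to follow the mean rate up to it, the reckoning made here from these two times gives an order of 1.16 and a factor of 2.23. With a scatter of 2 percentage points, the excess over 1 remains a rough reading.

The forecast gives an order of 1.2 and a factor of 2.3, and offers “a little Q lost to a poison” as one possible cause.

The flask gives an order of 1.2 and a factor of 2.20.

    Z + Q → X + Q, rate k1*[Z]*[Q]/(1 + ([Z]/Km1)) (0.275 M, k = 110 L mol⁻¹ min⁻¹)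
    Q ⇌ J (K = 0.440, k = 0.00848 min⁻¹)

In this flask Q is 88.0% of the catalyst at 0.300 h and 72.0% at 1.50 h, the remainder being J, a form outside the working round. The bill of 400 turnovers is paid at 0.632 h, a mean of 633 h⁻¹ per Q charged, and at that moment X is being made at 535 h⁻¹ per Q charged.

(All runs are calculated for an exercise; scatter was added.)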